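The numbers in the tables were generated by integration on assumed constants.

in all of them: Q 0.275 M

|  | Z | D | remark | time |
|---|---|---|---|---|
| teal | 0.12 M | 0.25 M | run made earlier |  |
| oak | 0.25 M | 0.250 M |  | 25 h |
| ash | 0.25 M | 0.250 M |  | 75 h |

teal run (percent of the Z charged)

| time / h | E / % | L / % | X / % | Z / % | G / % |
|---|---|---|---|---|---|
| 0.667 | 2.2 | 0 | 0 | 97.8 | 0.9 |
| 2.00 | 6.1 | 0.1 | 0 | 93.2 | 0 |
| 4.00 | 10.8 | 0.2 | 0 | 87.7 | 1.5 |
| 5.00 | 13.7 | 0 | 0 | 84.4 | 1.1 |
| 8.00 | 20.6 | 0.8 | 0.3 | 78.1 | 0.5 |

(standard deviation of a reading: 0.5 percentage points)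

- in percentages every species weighs as the Z in it: one J counts as two
- for L the J are counted in
- on the list of suspects stand: Z + L <-> J; G -> X; E + Q -> D + G; G + Q -> D + L; Z + Q -> D + E
- in an amount of L, one J counts as one L

* which of these there is most of at the end, counted by the Z in it, oak (E / X / Z / G / L)
* which of these there is most of at the end, counted by the Z in it, ash (E / X / Z / G / L)
* amount of the one of these that there is most of at the end, in percent of the Z charged, oak
* amount of the one of these that there is most of at the end, in percent of the Z charged, ash

- The trap I saw was to take the steady exponential fall of Z in teal as a property of Z and carry it unchanged to oak and ash. In teal, Z stood at 78.1% after 8.00 h, and I read from this a pseudo-first-order rate of 0.0309 h⁻¹.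
- [Q] was the first setting I looked at. It stayed at 0.275 M in oak, as in teal, so I kept that rate for the start of oak. Multiplied by 25 h, it gave 0.772, the turnover count N: the lifetimes of Z that pass if [Q] stays at its charge.
- [Z] was the second setting, and it rose from 0.12 M to 0.25 M. Q per Z therefore fell from 2.29 to 1.10, and with nearly equal charges [Q] falls along with [Z]. Z left then follows about one over one plus N, not e to the minus N, which gave me 56.4% for oak in place of 46.2%.
- Time was the third setting. The 75 h of ash gave a count of 2.32, so I reckoned Z left in ash at 30.1%.
- In teal, E had taken nearly all of the Z lost, so I expected E to pass Z near a count of 1, at about 32.4 h or somewhat later. I therefore committed to Z leading in oak and E leading in ash, with E below the 69.9% of the charge that I reckoned Z to have lost in ash.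
- [D] stood at 0.250 M in all three flasks, so I gave it no part in the count.
- The forecast gave Z at 56% for oak and E at 46% for ash, on the ground that “Q depletion dominates and the reaction stalls as Q runs out”.
- Oak gave Z at 54.6%, and ash gave E at 49.0%, with Z at 31.9%.

    Z + L ⇌ J, settled at all times (K = 4.40 M⁻¹)
    G → X (k = 0.0980 h⁻¹)
    E + Q → D + G (k = 0.0590 M⁻¹ h⁻¹)
    G + Q → D + L (k = 0.250 M⁻¹ h⁻¹)
    Z + Q → D + E (k = 0.120 M⁻¹ h⁻¹)

- The counts of 0.772 and 2.32 had put Z at 56.4% and 30.1%, so they missed oak and ash by 1.8 percentage points and 1.7 points. A neighbour of oak with 0.069 M of Q had Q as the limiting reagent, and its Z stood at 86% at the end. Counting the lifetimes of Q at the charged [Z] gave 0.702 for that neighbour, hence 49.6% of its charge of Q left, and it held 48.6% of that charge. At 25.0 h, oak made E 2.90 times faster than it used E up, each step taken net. At that moment Z + Q → D + E took the Q of oak 2.9 times faster than E + Q → D + G did.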